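## Analysis of the target

Target 23 is a p-terphenyl. Its central benzene ring (C1'–C6') carries 4-hydroxyphenyl rings at C1' and C4', benzoyloxy groups at C2' and C3', and free hydroxyls at C5' and C6'. There is no stereocenter, and the molecule has a symmetry element that exchanges the two outer rings and the two members of each oxygen pair. The sensitive groups are the two aryl benzoates (cleaved or shifted by base and nucleophiles) and the free catechol, which oxidizes readily. Every tetraoxygenated intermediate on the way is also electron-rich and air-sensitive. The first difficulty is that the central ring is hexasubstituted, so any bond made to it by substitution would have two ortho neighbours. The second is that the two catechol units are identical until they are acylated, and the benzoates must end up ortho to each other, not para. The strategy rests on the sequence aryl–O–O–aryl–O–O around the ring. C6', C1', C2' and C3', with one aryl group and three oxygens, correspond to the four-membered ring of dimethyl squarate 2 after one arylation. C4' (aryl) and C5' (oxygen) are a two-carbon aryl enol ether, so only the C5'–C6' bond has to be made to close the ring.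

## Retrosynthetic reasoning

**23 from 22.** The last bonds cut are four benzylic C–O bonds: the two benzyl ethers on the outer rings and the two bonds of the diphenylmethylene ketal bridging O5' and O6'. All four fall in one neutral hydrogenolysis, so the free catechol appears only in the final step, with no base or oxidant to follow. The benzoates have only each other and aryl-bearing carbons as ring neighbours, so they cannot migrate to the new hydroxyls.

**22 from 21.** The two O–acyl bonds are cut next. In 21 the only free hydroxyls are the two adjacent ones that are to be acylated, so an exhaustive benzoylation needs no selectivity.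

**21 from 20.** Cutting the two C–O bonds of the ketal leads to the symmetric tetraol 20. This is the point where the two catechols are told apart. A one-carbon bridge can only span two adjacent oxygens, so whichever catechol reacts, the two hydroxyls left over are ortho. This is exactly the relationship the benzoates need, and a stepwise acylation could not secure it. The ketal is chosen because it leaves in the same final operation as the benzyl ethers.

**20 from 19 from 18.** The tetraol is the reduced form of dihydroxyquinone 19, and 19 is the hydrolysis product of dimethoxyquinone 18. The detour through the quinone oxidation level is deliberate. As aryl methyl ethers the two methoxy groups could not be removed beside four benzyl ethers. In 18 they are vinylogous esters and yield to alkaline hydrolysis, which benzyl ethers ignore.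

**18 from 17.** Quinone 18 is the two-electron oxidation product of hydroquinone 17, so no skeletal bond is involved.

**17 from 14 (key disconnection).** The C5'–C6' bond is cut and the four-membered ring is restored between C6' and C3'. This gives the 4-hydroxy-4-vinylcyclobutenone 14, in which all six future ring carbons and all their substituents are already connected in the right order. The cut is made here because it turns the hexasubstituted benzene into an isomer that can be made by two carbonyl additions. The forward reaction is purely intramolecular, so crowding at the ring cannot be answered by an intermolecular side reaction. It has to open the cyclobutenone, close the six-membered ring and aromatize.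

**14 from 6 and 12.** The bond between the carbinol carbon (C3') and the aryl-bearing vinyl carbon (C4') is cut. This leads to cyclobutenedione 6 and the vinyllithium 13 derived from bromo enol ether 12. The forward addition must go to the carbonyl next to the methoxy-bearing carbon, which is the more electrophilic one because the other is a vinylogous ester. That regiochemistry places the two aryl groups para in the final ring.

**6 from 1 and 2.** The C1'–aryl bond is cut, giving aryl bromide 1 (through aryllithium 3) and dimethyl squarate 2. Addition to one of two equivalent carbonyls, followed by loss of one methoxy group, re-forms a dione that is now unsymmetrical and ready for the second addition.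

**12 from 10, and 10 from 7 and 8.** The C–Br bond of 12 comes from bromination and dehydrobromination of enol ether 10. The enol ether double bond is cut back to aldehyde 7 and phosphonium salt 8, a one-carbon homologation that delivers the oxygen destined for C5'.

## Alternatives that were turned down

**Alternative 1:** This plan cuts two bonds in each outer ring (C3''–C4'' and C5''–C6''). It traces the target to a central arene already carrying two buta-1,3-dien-2-yl groups, 5,6-bis(benzyloxy)-4,7-di(buta-1,3-dien-2-yl)-2,2-dimethyl-1,3-benzodioxole A2, and two molecules of the ethynylboronate A3. The forward key step is a double cobalt-catalysed (4+2) cycloaddition (low-valent cobalt–diphosphine catalyst) that gives the bis(cyclohexa-1,4-diene) A1 with boron para to the central ring.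

- For it: the cycloaddition is convergent and ligand-controlled in regiochemistry. The two catechols are differentiated from the start, one as an acetonide and one as benzyl ethers. On this point it is stronger than the chosen route, which has to separate a mono-ketal from a symmetric tetraol.
- Against it: the key step builds the simplest part of the molecule, a para-substituted phenol ring that is bought in 1 and 7. The hexasubstituted central ring must already exist in A2, and A2 would have to be made by attaching two dienyl groups, each between two ortho oxygens, which is the crowded substitution the problem is about. After A1 there follow two dehydrogenations, two carbon–boron oxidations, reprotection of the new phenols, acetonide removal, benzoylation and hydrogenolysis.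
- Comparison: the chosen strategy gives up the built-in catechol differentiation. In return its ring-forming step creates the difficult ring itself, with the substitution pattern fixed by connectivity.

**Alternative 2:** This plan cuts three bonds of the central ring (C2'–C3', C4'–C5', C6'–C1'). The precursors are the silicon-tethered bis(ynol ether) A5 and bis(pinacolatoboryl)acetylene A6. The forward key step is a cyclopentadienylcobalt-mediated (2+2+2) cyclotrimerization to the benzodioxasilole A4.

- For it: three ring bonds and the whole central ring are formed in one step. The catechols are differentiated from the outset, one as a silylene and one as a pair of carbon–boron bonds. The end game is short: oxidation of both C–B bonds, benzoylation, desilylation, hydrogenolysis. On bond economy and on catechol differentiation it is stronger than the chosen route.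
- Against it: A5 is a silyl ynol ether twice over. Such O-silyl ynol ethers are configurationally fragile and prone to 1,3-shift of silicon from oxygen to carbon, and a dialkoxysilane carrying two of them has no close analogue. The ynolate needed to make it costs several steps. In the key step the tethered diyne has to co-trimerize with A6 in preference to oligomerization. The product A4 would carry two adjacent boryl groups wedged between aryl rings, which invites protodeboronation.
- Comparison: the risk lies both in making the precursor and in the key step. The chosen route offers a precursor that comes from stable purchasable compounds in four precedented steps, so its uncertainty is confined to one thermal rearrangement.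

**Alternative 3:** This plan cuts C1'–C2' and C4'–C5', each between an aryl-bearing carbon and a carbonyl carbon. It divides the ring into two identical arylpyruvic thioesters A8. The forward key step is a head-to-tail double Claisen condensation under soft enolization (magnesium halide and a tertiary amine), closing the ring as the dihydroxyquinone A7, which is the same compound as 19.

- For it: it mirrors the biosynthetic logic and is symmetric. It is clearly stronger in step economy, because A8 is a few steps from aldehyde 7 and A7 would replace everything up to step 7 of the chosen route.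
- Against it: A8 has three reactive sites: a readily enolized benzylic position, a highly electrophilic ketone and the thioester. The enol(ate) carbon must acylate at the thioester of a second molecule, but the ketone is the better electrophile. Aldol addition there, followed by lactonization, leads to five-membered butenolide dimers. Nothing in A8 enforces the Claisen mode. From A7 onward the end game is the same as in the chosen route, including the desymmetrization.
- Comparison: the chosen route is longer, but each carbon–carbon bond is formed by a step with one available pathway, and the regiochemistry follows from the known reactivity order of the two squarate-derived carbonyls.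

Key step: step 5

Remark: bromine–lithium exchange is retentive and the lithium of 13 sits cis to the methoxy oxygen, so the enol ether of precursor 14 is Z (methoxy cis to the four-membered ring); this geometry disappears on aromatization in step 5.

## Route

Step 1
Reactants: 1 1-(benzyloxy)-4-bromobenzene; 2 dimethyl squarate (3,4-dimethoxycyclobut-3-ene-1,2-dione)
Product: 6 3-[4-(benzyloxy)phenyl]-4-methoxycyclobut-3-ene-1,2-dione, via [4-(benzyloxy)phenyl]lithium 3 (not isolated), via lithium alkoxide adduct 4 (not isolated), via tertiary trifluoroacetate 5 (not isolated)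
Conditions: 1, n-BuLi, THF, −78 °C; cannulate into 2, THF, −78 °C; then (CF3CO)2O, −78 °C to 0 °C; aqueous work-up
Reagents that add atoms: none
Why: Bromine–lithium exchange gives aryllithium 3, which adds 1,2 to one of the two equivalent carbonyls of the squarate; trifluoroacetylation of alkoxide 4 makes the tertiary oxygen a leaving group, and the methoxy-stabilized cyclobutenyl cation from 5 loses its methyl group to trifluoroacetate, unveiling the second carbonyl (squarate 1,2-addition followed by acid-type rearrangement to a 3-alkoxy-4-arylcyclobutenedione).

Step 2
Reactants: 7 4-(benzyloxy)benzaldehyde; 8 (methoxymethyl)triphenylphosphonium chloride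
Product: 10 1-(benzyloxy)-4-(2-methoxyvinyl)benzene (E/Z mixture), via (methoxymethylene)triphenylphosphorane 9 (not isolated)
Conditions: 8, KOtBu, THF, 0 °C; then 7, 0 °C to rt
Reagents that add atoms: none
Why: Wittig olefination with the methoxymethylene ylide homologates the aldehyde to the enol ether; the E/Z ratio is of no consequence because both isomers give the same dibromide-derived oxocarbenium ion in step 3.

Step 3
Reactants: 10 1-(benzyloxy)-4-(2-methoxyvinyl)benzene
Product: 12 1-(benzyloxy)-4-[(Z)-1-bromo-2-methoxyvinyl]benzene, via 1,2-dibromo ether 11 (not isolated)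
Conditions: Br2 (1.0 equiv), CH2Cl2, −78 °C; then Et3N, −78 °C to rt
Reagents that add atoms: bromine, BrBr
Why: The enol ether is far more nucleophilic than the alkoxyarene ring and adds bromine at −78 °C; the α-bromo ether of 11 ionizes to an oxocarbenium ion and the amine removes the acidic benzylic proton, so bromine stays on the aryl-bearing carbon (bromination–dehydrobromination of an enol ether, as used for 2-bromovinyl ethers and 5-bromo-3,4-dihydro-2H-pyran). The isomer with bromine and methoxy cis is expected to predominate, as in those cases.

Step 4
Reactants: 12 1-(benzyloxy)-4-[(Z)-1-bromo-2-methoxyvinyl]benzene; 6 3-[4-(benzyloxy)phenyl]-4-methoxycyclobut-3-ene-1,2-dione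
Product: 14 racemic 2-[4-(benzyloxy)phenyl]-4-{(Z)-1-[4-(benzyloxy)phenyl]-2-methoxyvinyl}-4-hydroxy-3-methoxycyclobut-2-en-1-one, via vinyllithium 13 (not isolated)
Conditions: 12, t-BuLi (2.0 equiv), THF, −78 °C; cannulate into 6, THF, −78 °C; aq. NH4Cl, −78 °C
Reagents that add atoms: none
Why: Retentive bromine–lithium exchange gives 13 with lithium cis to the methoxy oxygen, where it is internally coordinated and cannot undergo anti β-elimination; 13 adds 1,2 to the carbonyl of 6 that lies next to the methoxy-bearing carbon, because the other carbonyl is deactivated as a vinylogous ester. The new carbinol stereocenter forms as a racemate and is destroyed in step 5.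

Step 5
Reactants: 14 racemic 2-[4-(benzyloxy)phenyl]-4-{(Z)-1-[4-(benzyloxy)phenyl]-2-methoxyvinyl}-4-hydroxy-3-methoxycyclobut-2-en-1-one
Product: 17 2,5-bis[4-(benzyloxy)phenyl]-3,6-dimethoxybenzene-1,4-diol, via dienylketene 15 (not isolated), via cyclohexa-2,4-dienone 16 (not isolated)
Conditions: degassed p-xylene, reflux (138 °C), Ar
Reagents that add atoms: none
Why: Heating breaks the C1–C4 bond of 14 in a thermal conrotatory 4-electron electrocyclic ring opening to dienylketene 15. The hydroxyl at C4, the strongest π-donor on that carbon, rotates outward (torquoselectivity), which turns the 1-aryl-2-methoxyvinyl group inward and leaves it cis to the ketene across the new C3=C4 bond. The ketene carbon and the methoxy-bearing vinyl terminus then join in a thermal disrotatory 6-electron electrocyclization that forms the C5'–C6' bond and closes the only new ring, the six-membered carbocycle, as cyclohexadienone 16. Enolization of the C–H at the new sp3 carbon aromatizes 16 to hydroquinone 17, which makes the sequence irreversible. This is the Moore rearrangement of 4-alkenyl-4-hydroxycyclobutenones to hydroquinones, the closest known reaction type. No stereocenter remains: C4 of 14 and the sp3 carbon of 16 both become sp2, and the Z geometry of the enol ether, which puts the methoxy group on the inside of the closing triene, should affect only the rate, since the ketene terminus has no in-plane substituent to clash with it. The selectivity required is that ring closure outruns lactonization of the minor ketene with an inward hydroxyl; because ring opening is reversible, material is funnelled into the aromatizing channel. The substitution pattern of 17 (aryl groups para, oxygens on the four other carbons) is fixed by the connectivity of 14 and needs no further control.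

Step 6
Reactants: 17 2,5-bis[4-(benzyloxy)phenyl]-3,6-dimethoxybenzene-1,4-diol
Product: 18 2,5-bis[4-(benzyloxy)phenyl]-3,6-dimethoxycyclohexa-2,5-diene-1,4-dione
Conditions: Ag2O, MgSO4, CH2Cl2, rt
Reagents that add atoms: none
Why: Two-electron oxidation of an electron-rich hydroquinone to the p-quinone under neutral conditions; the benzyl ethers and outer rings are untouched.

Step 7
Reactants: 18 2,5-bis[4-(benzyloxy)phenyl]-3,6-dimethoxycyclohexa-2,5-diene-1,4-dione
Product: 19 2,5-bis[4-(benzyloxy)phenyl]-3,6-dihydroxycyclohexa-2,5-diene-1,4-dione
Conditions: NaOH (aq, excess), THF/MeOH, 60 °C; then aq. HCl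
Reagents that add atoms: sodium hydroxide, [Na+].[OH-]
Why: Each methoxy group of 18 sits on the β-carbon of an enone (a vinylogous methyl ester), so hydroxide adds there and expels methoxide (addition–elimination); the product is held as its dianion until acidification, and benzyl aryl ethers are inert to aqueous base.

Step 8
Reactants: 19 2,5-bis[4-(benzyloxy)phenyl]-3,6-dihydroxycyclohexa-2,5-diene-1,4-dione
Product: 20 3,6-bis[4-(benzyloxy)phenyl]benzene-1,2,4,5-tetrol
Conditions: Na2S2O4, degassed THF/H2O, rt; used directly under Ar
Reagents that add atoms: none
Why: Dithionite reduction of a quinone to its hydroquinone; the tetraol is air-sensitive and is carried on without storage.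

Step 9
Reactants: 20 3,6-bis[4-(benzyloxy)phenyl]benzene-1,2,4,5-tetrol
Product: 21 4,7-bis[4-(benzyloxy)phenyl]-2,2-diphenyl-1,3-benzodioxole-5,6-diol
Conditions: Ph2CCl2 (0.9 equiv, slow addition), K2CO3, degassed MeCN, rt to 50 °C, Ar
Reagents that add atoms: dichlorodiphenylmethane, ClC(Cl)(c1ccccc1)c1ccccc1
Why: Catechol ketalization with a gem-dichloride (two successive substitutions through the chlorodiphenylmethyl cation, closing a five-membered dioxole). The two catechols are equivalent, so the reagent is kept limiting and a statistical mixture is to be expected, from which 21 is separated; unreacted 20 oxidizes in air to acidic 19, is removed by base extraction and is recycled through step 8.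

Step 10
Reactants: 21 4,7-bis[4-(benzyloxy)phenyl]-2,2-diphenyl-1,3-benzodioxole-5,6-diol
Product: 22 4,7-bis[4-(benzyloxy)phenyl]-2,2-diphenyl-1,3-benzodioxole-5,6-diyl dibenzoate
Conditions: BzCl (2.5 equiv), Et3N, DMAP (cat.), CH2Cl2, 0 °C to rt
Reagents that add atoms: benzoyl chloride, O=C(Cl)c1ccccc1
Why: DMAP-catalysed O-acylation of the only two free phenols; no other nucleophilic site is present, so exhaustive benzoylation gives the ortho-dibenzoate.

Step 11
Reactants: 22 4,7-bis[4-(benzyloxy)phenyl]-2,2-diphenyl-1,3-benzodioxole-5,6-diyl dibenzoate
Product: 23 4,5-dihydroxy-3,6-bis(4-hydroxyphenyl)-1,2-phenylene dibenzoate (target)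
Conditions: H2 (1 atm), Pd/C (10%), THF/EtOAc, rt
Reagents that add atoms: none
Why: Hydrogenolysis cleaves the benzylic C–O bonds of the two benzyl ethers and of the doubly benzylic ketal in one operation; aryl benzoates have no benzylic C–O bond and survive, and the aprotic neutral medium avoids transesterification.

## Compound list

1 | 1-(benzyloxy)-4-bromobenzene | Brc1ccc(OCc2ccccc2)cc1 | starting material
2 | dimethyl squarate | COC1=C(OC)C(=O)C1=O | starting material
3 | [4-(benzyloxy)phenyl]lithium | [Li]c1ccc(OCc2ccccc2)cc1 | intermediate (not isolated)
4 | lithium 1-[4-(benzyloxy)phenyl]-2,3-dimethoxy-4-oxocyclobut-2-en-1-olate (racemic) | [Li+].[O-]C1(c2ccc(OCc3ccccc3)cc2)C(OC)=C(OC)C1=O | intermediate (not isolated)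
5 | 1-[4-(benzyloxy)phenyl]-2,3-dimethoxy-4-oxocyclobut-2-en-1-yl trifluoroacetate (racemic) | O=C(OC1(c2ccc(OCc3ccccc3)cc2)C(OC)=C(OC)C1=O)C(F)(F)F | intermediate (not isolated)
6 | 3-[4-(benzyloxy)phenyl]-4-methoxycyclobut-3-ene-1,2-dione | COC1=C(c2ccc(OCc3ccccc3)cc2)C(=O)C1=O | intermediate
7 | 4-(benzyloxy)benzaldehyde | O=Cc1ccc(OCc2ccccc2)cc1 | starting material
8 | (methoxymethyl)triphenylphosphonium chloride | COC[P+](c1ccccc1)(c1ccccc1)c1ccccc1.[Cl-] | starting material
9 | (methoxymethylene)triphenylphosphorane | COC=P(c1ccccc1)(c1ccccc1)c1ccccc1 | intermediate (not isolated)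
10 | 1-(benzyloxy)-4-(2-methoxyvinyl)benzene (E/Z mixture) | COC=Cc1ccc(OCc2ccccc2)cc1 | intermediate
11 | 1-(benzyloxy)-4-(1,2-dibromo-2-methoxyethyl)benzene (diastereomer mixture) | COC(Br)C(Br)c1ccc(OCc2ccccc2)cc1 | intermediate (not isolated)
12 | 1-(benzyloxy)-4-[(Z)-1-bromo-2-methoxyvinyl]benzene | CO/C=C(\Br)c1ccc(OCc2ccccc2)cc1 | intermediate
13 | {(E)-1-[4-(benzyloxy)phenyl]-2-methoxyvinyl}lithium (lithium cis to methoxy) | CO/C=C(\[Li])c1ccc(OCc2ccccc2)cc1 | intermediate (not isolated)
14 | racemic 2-[4-(benzyloxy)phenyl]-4-{(Z)-1-[4-(benzyloxy)phenyl]-2-methoxyvinyl}-4-hydroxy-3-methoxycyclobut-2-en-1-one | COC1=C(c2ccc(OCc3ccccc3)cc2)C(=O)C1(O)/C(=C\OC)c1ccc(OCc2ccccc2)cc1 | intermediate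
15 | (3Z,5Z)-2,5-bis[4-(benzyloxy)phenyl]-4-hydroxy-3,6-dimethoxyhexa-1,3,5-trien-1-one | O=C=C(c1ccc(OCc2ccccc2)cc1)/C(OC)=C(O)\C(c1ccc(OCc2ccccc2)cc1)=C/OC | intermediate (not isolated)
16 | racemic 2,5-bis[4-(benzyloxy)phenyl]-4-hydroxy-3,6-dimethoxycyclohexa-2,4-dien-1-one | COC1C(=O)C(c2ccc(OCc3ccccc3)cc2)=C(OC)C(O)=C1c1ccc(OCc2ccccc2)cc1 | intermediate (not isolated)
17 | 2,5-bis[4-(benzyloxy)phenyl]-3,6-dimethoxybenzene-1,4-diol | COc1c(O)c(-c2ccc(OCc3ccccc3)cc2)c(OC)c(O)c1-c1ccc(OCc2ccccc2)cc1 | intermediate
18 | 2,5-bis[4-(benzyloxy)phenyl]-3,6-dimethoxycyclohexa-2,5-diene-1,4-dione | COC1=C(c2ccc(OCc3ccccc3)cc2)C(=O)C(OC)=C(c2ccc(OCc3ccccc3)cc2)C1=O | intermediate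
19 | 2,5-bis[4-(benzyloxy)phenyl]-3,6-dihydroxycyclohexa-2,5-diene-1,4-dione | OC1=C(c2ccc(OCc3ccccc3)cc2)C(=O)C(O)=C(c2ccc(OCc3ccccc3)cc2)C1=O | intermediate
20 | 3,6-bis[4-(benzyloxy)phenyl]benzene-1,2,4,5-tetrol | Oc1c(O)c(-c2ccc(OCc3ccccc3)cc2)c(O)c(O)c1-c1ccc(OCc2ccccc2)cc1 | intermediate
21 | 4,7-bis[4-(benzyloxy)phenyl]-2,2-diphenyl-1,3-benzodioxole-5,6-diol | Oc1c(O)c(-c2ccc(OCc3ccccc3)cc2)c2OC(c3ccccc3)(c3ccccc3)Oc2c1-c1ccc(OCc2ccccc2)cc1 | intermediate
22 | 4,7-bis[4-(benzyloxy)phenyl]-2,2-diphenyl-1,3-benzodioxole-5,6-diyl dibenzoate | O=C(Oc1c(OC(=O)c2ccccc2)c(-c2ccc(OCc3ccccc3)cc2)c2OC(c3ccccc3)(c3ccccc3)Oc2c1-c1ccc(OCc2ccccc2)cc1)c1ccccc1 | intermediate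
23 | 4,5-dihydroxy-3,6-bis(4-hydroxyphenyl)-1,2-phenylene dibenzoate | O=C(Oc1c(OC(=O)c2ccccc2)c(-c2ccc(O)cc2)c(O)c(O)c1-c1ccc(O)cc1)c1ccccc1 | target

## Step count and least certain steps

Total step count: 11. Longest linear sequence: 10 steps (7 → 10 → 12 → 14 → 17 → 18 → 19 → 20 → 21 → 22 → 23). The branch from 1 and 2 (step 1) joins at step 4.

**Step 5 (key step).** The most likely problem is a slow ring closure. The triene is fully substituted and the methoxy group of the Z enol ether points into the closing ring. Because the ring opening is reversible, a slow closure lets material escape through the minor ketene in which the hydroxyl has turned inward, and that ketene lactonizes to a butenolide. Fallback: remove the nucleophilic hydroxyl before heating. Setting out from 14, silylation (Me3SiCl, imidazole, DMF) should give the trimethylsilyl ether of 14, F1. Thermolysis of F1 under the conditions of step 5 leaves electrocyclization as the only irreversible exit and should give the mono-silylated hydroquinone F2. Dilute HCl in THF cleaves the silyl ether, and the route is rejoined at 17.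

**Step 9.** The first and second ketalization are not differentiated sterically or electronically, so over-reaction to the bis-ketal and under-reaction run side by side. The phenoxides of 20 are also prone to air oxidation back to 19. Fallback: break the symmetry one stage earlier, where the first reaction deactivates the second. Setting out from 18, hydrolysis with one equivalent of NaOH at rt should stop at the anion of the hydroxy-methoxyquinone F3. Na2S2O4 reduction gives the methoxy-triol F4, which contains a single catechol. Ph2CCl2 can therefore give only one ketal, the methoxyphenol F5. Oxidative demethylation of its 2-methoxyphenol unit with IBX gives the o-quinone F6, and Na2S2O4 reduction of F6 rejoins the route at 21.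

**Step 4.** The vinyllithium may lose lithium methoxide by β-elimination to the arylalkyne, or be protonated, before it adds. Attack at the vinylogous ester carbonyl would give the regioisomeric adduct. Fallback: use a vinyl nucleophile without a β-leaving group and bring in the C5' oxygen afterwards. 1-(Benzyloxy)-4-(1-bromovinyl)benzene F7 is made from commercial 4'-(benzyloxy)acetophenone with (PhO)3P/Br2, then Et3N. It is converted with t-BuLi into the 1-arylvinyllithium F8, which is added to 6 to give the adduct F9. Thermolysis of F9, which has no inward substituent, should give the methoxy-hydroquinone F10, and Ag2O oxidizes it to the quinone F11, which has one free ring position. Conjugate addition of methoxide (NaOMe, MeOH/THF) to that position and enolization rejoin the route at 17.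

**Step 3.** Bromination may spill over onto the benzyloxyphenyl ring, and the moisture-sensitive α-bromo ether may hydrolyse before HBr is lost. Fallback: pass through an isolable acetal. Setting out from 10, bromo-methoxylation (NBS, MeOH, 0 °C) gives the bromo acetal F12. Ionization of the acetal with Me3SiOTf in the presence of i-Pr2NEt and loss of the benzylic proton (acetal-to-enol-ether elimination) rejoins the route at 12.

## Further compounds

F1 | step 5 | racemic 2-[4-(benzyloxy)phenyl]-4-{(Z)-1-[4-(benzyloxy)phenyl]-2-methoxyvinyl}-3-methoxy-4-[(trimethylsilyl)oxy]cyclobut-2-en-1-one | COC1=C(c2ccc(OCc3ccccc3)cc2)C(=O)C1(O[Si](C)(C)C)/C(=C\OC)c1ccc(OCc2ccccc2)cc1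
F2 | step 5 | 2,5-bis[4-(benzyloxy)phenyl]-3,6-dimethoxy-4-[(trimethylsilyl)oxy]phenol | COc1c(O)c(-c2ccc(OCc3ccccc3)cc2)c(OC)c(O[Si](C)(C)C)c1-c1ccc(OCc2ccccc2)cc1
F3 | step 9 | 2,5-bis[4-(benzyloxy)phenyl]-3-hydroxy-6-methoxycyclohexa-2,5-diene-1,4-dione | COC1=C(c2ccc(OCc3ccccc3)cc2)C(=O)C(O)=C(c2ccc(OCc3ccccc3)cc2)C1=O
F4 | step 9 | 3,6-bis[4-(benzyloxy)phenyl]-5-methoxybenzene-1,2,4-triol | COc1c(O)c(-c2ccc(OCc3ccccc3)cc2)c(O)c(O)c1-c1ccc(OCc2ccccc2)cc1
F5 | step 9 | 4,7-bis[4-(benzyloxy)phenyl]-6-methoxy-2,2-diphenyl-1,3-benzodioxol-5-ol | COc1c(O)c(-c2ccc(OCc3ccccc3)cc2)c2OC(c3ccccc3)(c3ccccc3)Oc2c1-c1ccc(OCc2ccccc2)cc1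
F6 | step 9 | 4,7-bis[4-(benzyloxy)phenyl]-2,2-diphenyl-1,3-benzodioxole-5,6-dione | O=C1C(=O)C(c2ccc(OCc3ccccc3)cc2)=C2OC(c3ccccc3)(c3ccccc3)OC2=C1c1ccc(OCc2ccccc2)cc1
F7 | step 4 | 1-(benzyloxy)-4-(1-bromovinyl)benzene | C=C(Br)c1ccc(OCc2ccccc2)cc1
F8 | step 4 | {1-[4-(benzyloxy)phenyl]vinyl}lithium | [Li]C(=C)c1ccc(OCc2ccccc2)cc1
F9 | step 4 | racemic 2-[4-(benzyloxy)phenyl]-4-{1-[4-(benzyloxy)phenyl]vinyl}-4-hydroxy-3-methoxycyclobut-2-en-1-one | COC1=C(c2ccc(OCc3ccccc3)cc2)C(=O)C1(O)C(=C)c1ccc(OCc2ccccc2)cc1
F10 | step 4 | 2,5-bis[4-(benzyloxy)phenyl]-3-methoxybenzene-1,4-diol | COc1c(O)c(-c2ccc(OCc3ccccc3)cc2)cc(O)c1-c1ccc(OCc2ccccc2)cc1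
F11 | step 4 | 2,5-bis[4-(benzyloxy)phenyl]-3-methoxycyclohexa-2,5-diene-1,4-dione | COC1=C(c2ccc(OCc3ccccc3)cc2)C(=O)C=C(c2ccc(OCc3ccccc3)cc2)C1=O
F12 | step 3 | 1-(benzyloxy)-4-(1-bromo-2,2-dimethoxyethyl)benzene | COC(OC)C(Br)c1ccc(OCc2ccccc2)cc1
A1 | alternative 1 | 5,6-bis(benzyloxy)-2,2-dimethyl-4,7-bis[4-(4,4,5,5-tetramethyl-1,3,2-dioxaborolan-2-yl)cyclohexa-1,4-dien-1-yl]-1,3-benzodioxole | CC1(C)Oc2c(O1)c(C1=CCC(B3OC(C)(C)C(C)(C)O3)=CC1)c(OCc1ccccc1)c(OCc1ccccc1)c2C1=CCC(B2OC(C)(C)C(C)(C)O2)=CC1
A2 | alternative 1 | 5,6-bis(benzyloxy)-4,7-di(buta-1,3-dien-2-yl)-2,2-dimethyl-1,3-benzodioxole | CC1(C)Oc2c(O1)c(C(=C)C=C)c(OCc1ccccc1)c(OCc1ccccc1)c2C(=C)C=C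
A3 | alternative 1 | 2-ethynyl-4,4,5,5-tetramethyl-1,3,2-dioxaborolane | C#CB1OC(C)(C)C(C)(C)O1
A4 | alternative 2 | 4,7-bis[4-(benzyloxy)phenyl]-2,2-diisopropyl-5,6-bis(4,4,5,5-tetramethyl-1,3,2-dioxaborolan-2-yl)-1,3,2-benzodioxasilole | CC(C)[Si]1(C(C)C)Oc2c(O1)c(-c3ccc(OCc4ccccc4)cc3)c(B3OC(C)(C)C(C)(C)O3)c(B3OC(C)(C)C(C)(C)O3)c2-c2ccc(OCc3ccccc3)cc2
A5 | alternative 2 | bis({[4-(benzyloxy)phenyl]ethynyl}oxy)diisopropylsilane | CC(C)[Si](OC#Cc1ccc(OCc2ccccc2)cc1)(OC#Cc1ccc(OCc2ccccc2)cc1)C(C)C
A6 | alternative 2 | 1,2-bis(4,4,5,5-tetramethyl-1,3,2-dioxaborolan-2-yl)ethyne | CC1(C)OB(C#CB2OC(C)(C)C(C)(C)O2)OC1(C)C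
A7 | alternative 3 | 2,5-bis[4-(benzyloxy)phenyl]-3,6-dihydroxy-1,4-benzoquinone | O=C1C(O)=C(c2ccc(OCc3ccccc3)cc2)C(=O)C(O)=C1c1ccc(OCc2ccccc2)cc1
A8 | alternative 3 | S-ethyl 3-[4-(benzyloxy)phenyl]-2-oxopropanethioate | CCSC(=O)C(=O)Cc1ccc(OCc2ccccc2)cc1
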